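**Retrosynthetic overview**
- Last bonds: the C8 ester of (Z)-2-(acetoxymethyl)but-2-enoic acid and removal of a C3 silyl ether, leading back to a tricyclic C8 alcohol.
- Ring B (oxepane O–C5–C6–C7–C8–C9–C10) is closed last through C7–C8 by an intramolecular Hosomi–Sakurai reaction of an α-(silylmethyl)butenolide with the C8 aldehyde; this also creates the C11=C13 methylene.
- Rings A (oxepane O–C5–C4–C3–C2–C1–C10) and C (lactone) form together in the key step: in an acyclic cis-epoxy enoate the tertiary C10 hydroxyl opens the epoxide 7-exo at C5 and the freed C6 hydroxyl lactonises.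
- The cis-epoxy enoate comes from a Z-allylic alcohol (Sharpless epoxidation, oxidation, Z-selective olefination); C3/C4 come from an Evans syn-aldol between a linalool-derived aldehyde and a (Z)-pent-3-enoyl imide.
- C10 comes from (R)-linalool; ring order: A and C in one operation, then B.

Assumption: the SMILES is read literally, (3R,4R,5R,6R,7R,8R,10R); in this isomer C6 and C9 lie on opposite faces of ring A, so ring B spans the C5–O–C10 ether in the trans (inside–outside) sense, and C5 and C10 are therefore set independently of any ring bias.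

Numbering: germacranolide numbering of the target is used for all intermediates (C1–C10 carbocycle, C11–C13 lactone carbons, C14 methyl, C15 acetoxymethyl carbon).

**Step 1**
Reactants: 1 (R)-(−)-linalool
Product: 3 (3R)-3,7-dimethyloct-6-ene-1,3-diol, via B-alkyl-9-BBN adduct 2 (not isolated)
Conditions: 9-BBN (1.5 equiv), THF, 0 °C → rt; then NaOH (aq), H2O2, 0 °C
Reagents that add atoms: hydrogen peroxide, OO
Why: Hydroboration–oxidation, in which 9-BBN adds anti-Markovnikov and only to the monosubstituted vinyl group, so C8 becomes a primary alcohol while the chiral-pool C10 centre is untouched.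

**Step 2**
Reactants: 3 (3R)-3,7-dimethyloct-6-ene-1,3-diol
Product: 4 (3R)-3,7-dimethyl-1,3-bis(triethylsilyloxy)oct-6-ene
Conditions: Et3SiOTf (2.4 equiv), 2,6-lutidine, CH2Cl2, −78 → 0 °C
Reagents that add atoms: triethylsilyl triflate, CC[Si](CC)(CC)OS(=O)(=O)C(F)(F)F
Why: Silyl ether formation with the silyl triflate, which is reactive enough to cap the tertiary as well as the primary hydroxyl without touching a stereocentre.

**Step 3**
Reactants: 4 (3R)-3,7-dimethyl-1,3-bis(triethylsilyloxy)oct-6-ene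
Product: 6 (4R)-4-methyl-4,6-bis(triethylsilyloxy)hexanal, via secondary ozonide 5 (not isolated)
Conditions: O3, CH2Cl2, −78 °C; then PPh3, −78 °C → rt
Reagents that add atoms: ozone, [O-][O+]=O
Why: Ozonolysis with reductive work-up cleaves the only alkene to the C3 aldehyde and acetone.

**Step 4**
Reactants: 7 (2-carboxyethyl)triphenylphosphonium bromide; 8 2-[(4-methoxybenzyl)oxy]acetaldehyde
Product: 10 (Z)-5-[(4-methoxybenzyl)oxy]pent-3-enoic acid, via phosphorane carboxylate 9 (not isolated)
Conditions: NaN(SiMe3)2 (2.1 equiv), THF, −78 → 0 °C; then 8, −78 °C → rt; aq. HCl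
Reagents that add atoms: none
Why: Wittig olefination with a non-stabilised phosphorane under lithium-free conditions is kinetically Z-selective and gives the skipped (β,γ) unsaturated acid.

**Step 5**
Reactants: 10 (Z)-5-[(4-methoxybenzyl)oxy]pent-3-enoic acid; 11 (S)-4-benzyl-1,3-oxazolidin-2-one
Product: 13 (S)-4-benzyl-3-[(Z)-5-(4-methoxybenzyloxy)pent-3-enoyl]-1,3-oxazolidin-2-one, via mixed pivalic anhydride 12 (not isolated)
Conditions: tBuCOCl, Et3N, THF, −20 °C; then 11, LiCl, −20 °C → rt
Reagents that add atoms: none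
Why: N-Acylation of the oxazolidinone through the mixed pivalic anhydride under mild LiCl/Et3N activation, which does not move the Z-alkene into conjugation.

**Step 6**
Reactants: 6 (4R)-4-methyl-4,6-bis(triethylsilyloxy)hexanal; 13 (S)-4-benzyl-3-[(Z)-5-(4-methoxybenzyloxy)pent-3-enoyl]-1,3-oxazolidin-2-one
Product: 15 Evans syn-aldol adduct (2S,3R,6R in the octanoyl chain; C3 hydroxyl free), via dibutylboron Z-enolate 14 (not isolated)
Conditions: Bu2BOTf, iPr2NEt, CH2Cl2, −78 → 0 °C; then 6, −78 → 0 °C; pH 7 buffer, MeOH, H2O2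
Reagents that add atoms: none
Why: Evans syn-aldol reaction, in which the Z-boron enolate 14 reacts through a Zimmerman–Traxler chair on the face away from the benzyl group, setting C3 (R) and C4 with O3 and C5 syn, independently of C10.

**Step 7**
Reactants: 15 Evans syn-aldol adduct
Product: 16 3-O-tert-butyldimethylsilyl ether of the aldol adduct
Conditions: tBuMe2SiOTf, 2,6-lutidine, CH2Cl2, 0 °C
Reagents that add atoms: tert-butyldimethylsilyl triflate, CC(C)(C)[Si](C)(C)OS(=O)(=O)C(F)(F)F
Why: Silylation of the hindered secondary C3 hydroxyl with the silyl triflate, so that only O8 can be acylated at the end.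

**Step 8**
Reactants: 16 3-O-silyl aldol imide
Product: 17 C15 primary alcohol (3-OTBS; Z-allylic PMB ether; 8,10-bis-OTES)
Conditions: LiBH4, MeOH (1 equiv), THF, 0 °C; aq. NaOH work-up
Reagents that add atoms: none
Why: Reductive cleavage of the N-acyl oxazolidinone with LiBH4 gives the C15 alcohol without epimerising C4 and returns the auxiliary.

**Step 9**
Reactants: 17 C15 primary alcohol
Product: 18 C15 acetate
Conditions: Ac2O, pyridine, DMAP (cat.), CH2Cl2, 0 °C → rt
Reagents that add atoms: acetic anhydride, CC(=O)OC(C)=O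
Why: Acetylation installs the C15 acetate of the target early, and it is carried unchanged to the end.

**Step 10**
Reactants: 18 C15 acetate
Product: 19 (Z)-allylic alcohol (C7 hydroxyl free)
Conditions: DDQ, CH2Cl2/pH 7 buffer (10:1), 0 °C
Reagents that add atoms: none
Why: Oxidative cleavage of the 4-methoxybenzyl ether by DDQ frees the Z-allylic alcohol and leaves silyl ethers and the acetate alone.

**Step 11**
Reactants: 19 (Z)-allylic alcohol
Product: 20 cis-2,3-epoxy alcohol (C5 S, C6 R)
Conditions: Ti(OiPr)4 (0.5 equiv), D-(−)-diethyl tartrate (0.6 equiv), tBuOOH, 4 Å molecular sieves, CH2Cl2, −20 °C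
Reagents that add atoms: tert-butyl hydroperoxide, CC(C)(C)OO
Why: Sharpless asymmetric epoxidation, in which the D-(−)-tartrate complex selects the alkene face that gives the cis-epoxide with C5 (S) and C6 (R) under reagent control (also the face syn to C15 in the allylic-strain-minimised conformer).

**Step 12**
Reactants: 20 cis-2,3-epoxy alcohol
Product: 21 cis-epoxy aldehyde (C7 aldehyde)
Conditions: Dess–Martin periodinane, pyridine, CH2Cl2, 0 °C → rt
Reagents that add atoms: none
Why: Dess–Martin oxidation of the primary epoxy alcohol under buffered conditions that do not epimerise C6.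

**Step 13**
Reactants: 22 methyl 2-[bis(2,2,2-trifluoroethoxy)phosphoryl]acetate
Product: 24 methyl 2-[bis(2,2,2-trifluoroethoxy)phosphoryl]-3-(trimethylsilyl)propanoate (racemic), via sodium phosphonoacetate enolate 23 (not isolated)
Conditions: NaH, DMF, 0 °C; then ICH2SiMe3, 60 °C
Reagents that add atoms: (iodomethyl)trimethylsilane, C[Si](C)(C)CI
Why: SN2 C-alkylation of the stabilised phosphonoacetate anion with the α-silyl iodide gives the α-(silylmethyl) Still–Gennari reagent that carries C11, C12 and C13.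

**Step 14**
Reactants: 21 cis-epoxy aldehyde; 24 methyl 2-[bis(2,2,2-trifluoroethoxy)phosphoryl]-3-(trimethylsilyl)propanoate
Product: 26 cis-epoxy enoate (methyl ester cis to C6; CH2SiMe3 on C11), via potassium phosphonate carbanion 25 (not isolated)
Conditions: KN(SiMe3)2, 18-crown-6, THF, −78 °C; then 21, −78 °C
Reagents that add atoms: none
Why: Still–Gennari-type Horner–Wadsworth–Emmons olefination, whose electron-poor phosphonate eliminates under kinetic control to put the ester cis to C6 (E by CIP only because CH2SiMe3 outranks CO2Me), the geometry needed for lactonisation.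

**Step 15 (key step)**
Reactants: 26 cis-epoxy enoate
Product: 29 ring A oxepane carrying the 3-(trimethylsilylmethyl)butenolide ring C at C5 and a free C8 alcohol, via desilylated epoxy enoate diol 27 (not isolated), via ring A hydroxy ester 28 (not isolated)
Conditions: CSA (0.3 equiv), MeOH (10 equiv), CH2Cl2, 0 °C → rt
Reagents that add atoms: none
Why: Acid-triggered cascade in which both Et3Si ethers are methanolysed, the tertiary C10 hydroxyl opens the epoxide 7-exo-tet at C5 with inversion to form ring A and set C5 (R) (attack at C6 is disfavoured by the adjacent electron-poor alkene and the larger ring), and the released C6 hydroxyl lactonises onto the cis ester with retention to form ring C.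

**Step 16**
Reactants: 29 ring A–butenolide alcohol
Product: 30 ring A–butenolide C8 aldehyde
Conditions: Dess–Martin periodinane, pyridine, CH2Cl2, 0 °C → rt
Reagents that add atoms: none
Why: Dess–Martin oxidation of the primary C8 alcohol to the aldehyde under neutral conditions that spare the β-alkoxy aldehyde and the allylsilane.

**Step 17**
Reactants: 30 ring A–butenolide C8 aldehyde
Product: 31 tricyclic C8 alcohol (rings A, B and C; exocyclic methylene; 3-OTBS; 15-OAc)
Conditions: BF3·OEt2 (2 equiv), CH2Cl2 (2 mM), −78 → −20 °C; aq. NaHCO3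
Reagents that add atoms: none
Why: Intramolecular Hosomi–Sakurai allylation, in which C7 adds to the activated aldehyde and loss of silicon unveils the C11=C13 methylene; the tether forces the new C7–C8 bond cis to C5 on the lactone, and a synclinal transition state with the complexed oxygen exo is expected to place the C8 hydroxyl cis to C11 while ring B closes across the trans-disposed arms.

**Step 18**
Reactants: 32 methyl but-2-ynoate
Product: 34 methyl (Z)-2-(hydroxymethyl)but-2-enoate, via α-aluminated enoate 33 (not isolated)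
Conditions: iBu2AlH, HMPA, THF, 0 °C; then (CH2O)n, 0 °C → rt; aq. HCl
Reagents that add atoms: formaldehyde (from paraformaldehyde), C=O
Why: Conjugate syn-hydroalumination of the ynoate puts the methyl group cis to the ester, and the vinylalane is trapped by formaldehyde with retention (vinylalumination) to give the Z-alkene.

**Step 19**
Reactants: 34 methyl (Z)-2-(hydroxymethyl)but-2-enoate
Product: 35 (Z)-2-(hydroxymethyl)but-2-enoic acid
Conditions: LiOH, THF/H2O (3:1), 0 °C; then aq. HCl to pH 2
Reagents that add atoms: lithium hydroxide, [Li+].[OH-]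
Why: Saponification of the methyl ester at low temperature keeps the Z geometry.

**Step 20**
Reactants: 35 (Z)-2-(hydroxymethyl)but-2-enoic acid
Product: 36 (Z)-2-(acetoxymethyl)but-2-enoic acid
Conditions: Ac2O, pyridine, 0 °C → rt; aqueous work-up
Reagents that add atoms: acetic anhydride, CC(=O)OC(C)=O
Why: O-Acetylation of the primary alcohol, with the free carboxylic acid recovered on aqueous work-up.

**Step 21**
Reactants: 31 tricyclic C8 alcohol; 36 (Z)-2-(acetoxymethyl)but-2-enoic acid
Product: 38 3-O-tert-butyldimethylsilyl ether of the target, via trichlorobenzoyl mixed anhydride 37 (not isolated)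
Conditions: 2,4,6-Cl3C6H2COCl, Et3N, toluene, rt; then 31, toluene, 80 °C
Reagents that add atoms: none
Why: Yamaguchi-type esterification through the mixed anhydride without DMAP, conditions used for angelate-type acids to avoid Z to E isomerisation, acylates O8 with retention at C8.

**Step 22**
Reactants: 38 3-O-tert-butyldimethylsilyl ether of the target
Product: 39 CNP0426612.2 (target)
Conditions: HF·pyridine, pyridine, THF, 0 °C → rt
Reagents that add atoms: none
Why: Fluoride-mediated cleavage of the secondary silyl ether under buffered conditions leaves both acetates, the allylic ester and the α-methylene lactone intact.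

**Compound list**
1 | (R)-(−)-linalool, (3R)-3,7-dimethylocta-1,6-dien-3-ol | C=C[C@](C)(O)CCC=C(C)C | starting material
2 | (3S)-1-(9-borabicyclo[3.3.1]nonan-9-yl)-3,7-dimethyloct-6-en-3-ol | C1CCC2CCCC1B2CC[C@](C)(O)CCC=C(C)C | intermediate
3 | (3R)-3,7-dimethyloct-6-ene-1,3-diol | OCC[C@](C)(O)CCC=C(C)C | intermediate
4 | (3R)-3,7-dimethyl-1,3-bis(triethylsilyloxy)oct-6-ene | CC[Si](CC)(CC)OCC[C@](C)(O[Si](CC)(CC)CC)CCC=C(C)C | intermediate
5 | secondary ozonide (3,3-dimethyl-1,2,4-trioxolane) of 4 | CC[Si](CC)(CC)OCC[C@](C)(O[Si](CC)(CC)CC)CCC1OOC(C)(C)O1 | intermediate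
6 | (4R)-4-methyl-4,6-bis(triethylsilyloxy)hexanal (C3 aldehyde) | CC[Si](CC)(CC)OCC[C@](C)(O[Si](CC)(CC)CC)CCC=O | intermediate
7 | (2-carboxyethyl)triphenylphosphonium bromide | OC(=O)CC[P+](c1ccccc1)(c1ccccc1)c1ccccc1.[Br-] | starting material
8 | 2-[(4-methoxybenzyl)oxy]acetaldehyde | COc1ccc(COCC=O)cc1 | starting material
9 | sodium 3-(triphenylphosphoranylidene)propanoate | [Na+].[O-]C(=O)CC=P(c1ccccc1)(c1ccccc1)c1ccccc1 | intermediate
10 | (Z)-5-[(4-methoxybenzyl)oxy]pent-3-enoic acid | COc1ccc(COC/C=C\CC(=O)O)cc1 | intermediate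
11 | (S)-4-benzyl-1,3-oxazolidin-2-one | O=C1N[C@@H](Cc2ccccc2)CO1 | starting material
12 | pivalic (Z)-5-[(4-methoxybenzyl)oxy]pent-3-enoic anhydride | COc1ccc(COC/C=C\CC(=O)OC(=O)C(C)(C)C)cc1 | intermediate
13 | (S)-4-benzyl-3-[(Z)-5-(4-methoxybenzyloxy)pent-3-enoyl]-1,3-oxazolidin-2-one | COc1ccc(COC/C=C\CC(=O)N2C(=O)OC[C@@H]2Cc3ccccc3)cc1 | intermediate
14 | dibutylboron Z-enolate of 13 | CCCCB(CCCC)O/C(=C\C=C/COCc1ccc(OC)cc1)N2C(=O)OC[C@@H]2Cc3ccccc3 | intermediate
15 | (S)-4-benzyl-3-[(2S,3R,6R)-3-hydroxy-2-[(Z)-3-(4-methoxybenzyloxy)prop-1-enyl]-6-methyl-6,8-bis(triethylsilyloxy)octanoyl]-1,3-oxazolidin-2-one | CC[Si](CC)(CC)OCC[C@](C)(O[Si](CC)(CC)CC)CC[C@@H](O)[C@@H](C(=O)N1C(=O)OC[C@@H]1Cc2ccccc2)/C=C\COCc3ccc(OC)cc3 | intermediate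
16 | 3-O-tert-butyldimethylsilyl ether of 15 | CC[Si](CC)(CC)OCC[C@](C)(O[Si](CC)(CC)CC)CC[C@@H](O[Si](C)(C)C(C)(C)C)[C@@H](C(=O)N1C(=O)OC[C@@H]1Cc2ccccc2)/C=C\COCc3ccc(OC)cc3 | intermediate
17 | (2R,3R,6R)-3-(tert-butyldimethylsilyloxy)-2-[(Z)-3-(4-methoxybenzyloxy)prop-1-enyl]-6-methyl-6,8-bis(triethylsilyloxy)octan-1-ol (C15 alcohol) | CC[Si](CC)(CC)OCC[C@](C)(O[Si](CC)(CC)CC)CC[C@@H](O[Si](C)(C)C(C)(C)C)[C@@H](CO)/C=C\COCc1ccc(OC)cc1 | intermediate
18 | C15 acetate of 17 | CC[Si](CC)(CC)OCC[C@](C)(O[Si](CC)(CC)CC)CC[C@@H](O[Si](C)(C)C(C)(C)C)[C@@H](COC(C)=O)/C=C\COCc1ccc(OC)cc1 | intermediate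
19 | (2Z,4R,5R,8R)-4-(acetoxymethyl)-5-(tert-butyldimethylsilyloxy)-8-methyl-8,10-bis(triethylsilyloxy)dec-2-en-1-ol (C7 allylic alcohol) | CC[Si](CC)(CC)OCC[C@](C)(O[Si](CC)(CC)CC)CC[C@@H](O[Si](C)(C)C(C)(C)C)[C@@H](COC(C)=O)/C=C\CO | intermediate
20 | cis-epoxy alcohol of 19 (C5–C6 epoxide, C5 S, C6 R) | CC[Si](CC)(CC)OCC[C@](C)(O[Si](CC)(CC)CC)CC[C@@H](O[Si](C)(C)C(C)(C)C)[C@@H](COC(C)=O)[C@@H]1O[C@@H]1CO | intermediate
21 | cis-epoxy aldehyde (C7 aldehyde) | CC[Si](CC)(CC)OCC[C@](C)(O[Si](CC)(CC)CC)CC[C@@H](O[Si](C)(C)C(C)(C)C)[C@@H](COC(C)=O)[C@@H]1O[C@@H]1C=O | intermediate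
22 | methyl 2-[bis(2,2,2-trifluoroethoxy)phosphoryl]acetate | COC(=O)CP(=O)(OCC(F)(F)F)OCC(F)(F)F | starting material
23 | sodium salt (carbanion) of 22 | [Na+].COC(=O)[CH-]P(=O)(OCC(F)(F)F)OCC(F)(F)F | intermediate
24 | methyl 2-[bis(2,2,2-trifluoroethoxy)phosphoryl]-3-(trimethylsilyl)propanoate (racemic) | COC(=O)C(C[Si](C)(C)C)P(=O)(OCC(F)(F)F)OCC(F)(F)F | intermediate
25 | potassium salt (carbanion) of 24 | [K+].COC(=O)[C-](C[Si](C)(C)C)P(=O)(OCC(F)(F)F)OCC(F)(F)F | intermediate
26 | cis-epoxy enoate: methyl 2-(trimethylsilylmethyl)alk-2-enoate with ester cis to C6, C5–C6 cis-epoxide, 3-OTBS, 15-OAc, 8,10-bis-OTES | CC[Si](CC)(CC)OCC[C@](C)(O[Si](CC)(CC)CC)CC[C@@H](O[Si](C)(C)C(C)(C)C)[C@@H](COC(C)=O)[C@@H]1O[C@@H]1/C=C(/C[Si](C)(C)C)C(=O)OC | intermediate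
27 | 8,10-diol of 26 (both Et3Si groups removed) | OCC[C@](C)(O)CC[C@@H](O[Si](C)(C)C(C)(C)C)[C@@H](COC(C)=O)[C@@H]1O[C@@H]1/C=C(/C[Si](C)(C)C)C(=O)OC | intermediate
28 | ring A oxepane with C6 hydroxyl and uncyclised cis methyl enoate | COC(=O)/C(C[Si](C)(C)C)=C\[C@@H](O)[C@@H]1O[C@@](C)(CCO)CC[C@@H](O[Si](C)(C)C(C)(C)C)[C@H]1COC(C)=O | intermediate
29 | ring A oxepane with 3-(trimethylsilylmethyl)furan-2(5H)-on-5-yl group at C5 (ring C), 2-hydroxyethyl and methyl at C10, 3-OTBS, 15-OAc | C[Si](C)(C)CC1=C[C@@H](OC1=O)[C@@H]2O[C@@](C)(CCO)CC[C@@H](O[Si](C)(C)C(C)(C)C)[C@H]2COC(C)=O | intermediate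
30 | C8 aldehyde of 29 | C[Si](C)(C)CC1=C[C@@H](OC1=O)[C@@H]2O[C@@](C)(CC=O)CC[C@@H](O[Si](C)(C)C(C)(C)C)[C@H]2COC(C)=O | intermediate
31 | tricyclic 8-hydroxy α-methylene lactone (3-OTBS, 15-OAc; all centres as in target) | C=C1C(=O)O[C@H]2[C@@H]3O[C@](C)(CC[C@@H](O[Si](C)(C)C(C)(C)C)[C@H]3COC(C)=O)C[C@@H](O)[C@@H]12 | intermediate
32 | methyl but-2-ynoate | CC#CC(=O)OC | starting material
33 | methyl 2-(diisobutylalumanyl)but-2-enoate (methyl cis to ester) | C/C=C(/[Al](CC(C)C)CC(C)C)C(=O)OC | intermediate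
34 | methyl (Z)-2-(hydroxymethyl)but-2-enoate | C/C=C(/CO)C(=O)OC | intermediate
35 | (Z)-2-(hydroxymethyl)but-2-enoic acid | C/C=C(/CO)C(=O)O | intermediate
36 | (Z)-2-(acetoxymethyl)but-2-enoic acid | C/C=C(/COC(C)=O)C(=O)O | intermediate
37 | (Z)-2-(acetoxymethyl)but-2-enoic 2,4,6-trichlorobenzoic anhydride | C/C=C(/COC(C)=O)C(=O)OC(=O)c1c(Cl)cc(Cl)cc1Cl | intermediate
38 | 3-O-tert-butyldimethylsilyl ether of the target | C=C1C(=O)O[C@H]2[C@@H]3O[C@](C)(CC[C@@H](O[Si](C)(C)C(C)(C)C)[C@H]3COC(C)=O)C[C@@H](OC(=O)/C(=C\C)COC(C)=O)[C@@H]12 | intermediate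
39 | CNP0426612.2, (3R,4R,5R,6R,7R,8R,10R) | C=C1C(=O)O[C@H]2[C@@H]3O[C@](C)(CC[C@@H](O)[C@H]3COC(C)=O)C[C@@H](OC(=O)/C(=C\C)COC(C)=O)[C@@H]12 | target

**Step count and risks**

Total step count: 22. Longest linear sequence: 16 steps from (R)-linalool (steps 1–3, 6–12, 14–17, 21, 22).

Most likely to fail, first: step 17. Ring B has to close across arms that sit trans on ring A, giving a strained inside–outside bicycle, and the electron-poor allylsilane is a weak nucleophile; the C8 configuration is also only predicted. The fallback sets out from 30: bromodesilylation with N-bromosuccinimide (CH2Cl2, −78 °C) gives the β-bromo-α-methylene lactone aldehyde F1. Its allylic bromide is then converted with CrCl2 (THF/DMF, high dilution, rt) into an allylchromium species that adds to the aldehyde through a closed six-membered transition state, a Nozaki–Hiyama-type ring closure that tolerates strained rings, and this comes back to the route at 31.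

Second: step 15. The C15 acetate carbonyl can compete for C5 through a six-membered acyloxonium ion, methanol can open the epoxide before the tertiary hydroxyl is free, and the C3 silyl ether may be lost. The fallback sets out from 21 and reverses the order of events: aqueous acid (AcOH/THF/H2O) removes both Et3Si groups while the formyl group deactivates C6, so the tertiary hydroxyl attacks C5 and gives the ring A α-hydroxy aldehyde F2. Z-selective olefination of F2 with 24 (excess KN(SiMe3)2, 18-crown-6, −78 °C) is followed by spontaneous lactonisation and comes back to the route at 29.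

Third: step 11. Z-allylic alcohols with a bulky allylic substituent are slow and sometimes poorly selective substrates for the titanium–tartrate epoxidation. The fallback sets out from 17 and uses substrate control instead: VO(acac)2/tBuOOH epoxidation directed by the free homoallylic C15 hydroxyl, which under allylic-strain control delivers oxygen to the same face, gives the C15-hydroxy cis-epoxide PMB ether F3. Acetylation (Ac2O, pyridine) gives the C15-acetoxy cis-epoxide PMB ether F4, and DDQ cleavage of the 4-methoxybenzyl ether comes back to the route at 20.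

Further compounds
F1 | step 17 | β-bromo-α-methylene lactone aldehyde (bromide at C7, mixture of C7 epimers; ring A as in 30) | C=C1C(Br)[C@@H](OC1=O)[C@@H]2O[C@@](C)(CC=O)CC[C@@H](O[Si](C)(C)C(C)(C)C)[C@H]2COC(C)=O
F2 | step 15 | ring A α-hydroxy aldehyde (C6 hydroxyl, C7 aldehyde, C8 alcohol, 3-OTBS, 15-OAc) | O=C[C@@H](O)[C@@H]1O[C@@](C)(CCO)CC[C@@H](O[Si](C)(C)C(C)(C)C)[C@H]1COC(C)=O
F3 | step 11 | C15-hydroxy cis-epoxide with C7 4-methoxybenzyl ether | CC[Si](CC)(CC)OCC[C@](C)(O[Si](CC)(CC)CC)CC[C@@H](O[Si](C)(C)C(C)(C)C)[C@@H](CO)[C@@H]1O[C@@H]1COCc2ccc(OC)cc2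
F4 | step 11 | C15-acetoxy cis-epoxide with C7 4-methoxybenzyl ether | CC[Si](CC)(CC)OCC[C@](C)(O[Si](CC)(CC)CC)CC[C@@H](O[Si](C)(C)C(C)(C)C)[C@@H](COC(C)=O)[C@@H]1O[C@@H]1COCc2ccc(OC)cc2
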